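Summer cannot have put two ligands on each complex. Its charge gives 1.28 incoming ligand per starting complex, so for a double exchange the incoming ligand is the limiting reagent, and yet by 8.00 h the starting complex and the complex with one exchanged together read 10.0%. So I read a rule from the runs instead of reckoning a plain chain of exchanges.

| setting | summer | spring | noon | delta | zeta | gamma |
|---|---|---|---|---|---|---|
| starting complex | 0.050 M | 0.050 M | 0.050 M | 0.050 M | 0.050 M | 0.050 M |
| incoming ligand | 0.064 M | 0.11 M | 0.16 M | 0.0600 M | 0.125 M | 0.200 M |
| remark | run made earlier | run made earlier | run made earlier |  |  |  |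
| time |  |  |  | 8.0 h | 8.0 h | 8.0 h |

- summer (time / h: complex with one exchanged / %, starting complex / %): 1.50: 18, 21; 3.00: 15, 14; 5.00: 9, 8; 6.00: 8, 4; 8.00: 7, 3
- spring (time / h: complex with one exchanged / %, starting complex / %): 0.667: 20, 25; 1.33: 15, 13; 2.50: 13, 9; 4.00: 9, 4; 8.00: 3, 2
- noon (time / h: complex with one exchanged / %, starting complex / %): 1.50: 13, 9; 3.00: 8, 4; 5.00: 4, 0; 6.00: 4, 4; 8.00: 1, 0

(standard deviation of a reading: 1.5 percentage points)



- amount of complex with one exchanged at the end, in percent of the starting complex charged, for each flask in turn (delta, zeta, gamma)

Turn the time first. By hand, a longer wait should thin out the complex with one exchanged, and spring does that, reading 9% at 4.00 h and 3% at 8.00 h. But delta, zeta and gamma stop at 8.0 h, the time of the last reading in each earlier run. Compare end with end, and time drops out.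

Then turn the ligand. By hand, more [incoming ligand] should push the complex with one exchanged onward, and the end readings do fall: 7% in summer, 3% in spring, 1% in noon. Noon's small reading carries a scatter of 1.5 percentage points, so I leave it out and use summer and spring:

ln(7% / 3%) / (0.11 M − 0.064 M) = 18.4 M⁻¹

Call this the ligand price, the fall in the logarithm of the end amount per unit of [incoming ligand] charged, with the starting complex held at 0.050 M and the end at 8.0 h; it is a reading and carries the scatter of its two end values. My own reckoning pays it from summer for delta and from spring for the other two:

delta: 7.54%
zeta: 2.28%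
gamma: 0.572%

The forecast gives 6.5%, 2.7% and 0.6%, from values “roughly falling exponentially with ligand”. That is the shape of my rule, though its delta is lower than mine and its zeta higher.

    starting complex + incoming ligand ⇌ leaving ligand + complex with one exchanged (K = 1.00, k = 0.450 M⁻¹ min⁻¹)
    complex with one exchanged + incoming ligand ⇌ leaving ligand + complex with two exchanged (K = 2.40, k = 0.680 M⁻¹ min⁻¹)
    complex with two exchanged + incoming ligand ⇌ leaving ligand + complex with three exchanged (K = 35.0, k = 0.0510 M⁻¹ min⁻¹)
    2 starting complex → homo dimer (k = 0.180 M⁻¹ min⁻¹)
    leaving ligand → by-product carried off (k = 0.0150 min⁻¹)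

Delta ends at 8.92%, zeta at 2.38% and gamma at 0.239%, and the forecast stands within the margin. At 8.00 h delta holds 39.8% of its charged complex as homo dimer, each dimer counted as two, and that form took up no incoming ligand. Paid from delta's simulated value, the ligand price gives zeta 2.69% against the 2.38% it holds. Paid from zeta's, it gives gamma 0.598% against 0.239%.

(The data were computed with constants of no real substance; the scatter is artificial.)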